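## Structural features

Lupalbigenin is an isoflavone: ring A (a benzene ring) is fused to ring C (a 4-pyranone) to give a chromen-4-one, and ring B, a phenol, is bonded to C3 of ring C through the C3–C1' bond. Ring A carries hydroxyls at C5 and C7 with a prenyl group between them at C6; ring B carries a hydroxyl at C4' with a prenyl group beside it at C3'. The target has no stereocentre, so no stereocentres stand next to each other; the only one on the route, C3 of the ring-closure product, is transient. The fragile parts are the two trisubstituted alkenes, each ortho to a phenol. Acid adds the phenol across them to give 2,2-dimethylchroman rings, and hydrogenation, halogens, peracids and strong Lewis acids attack them, which excludes benzyl ethers and boron halides. The real difficulty is regiochemical: the prenyl group must end at C6 and not at C8, so the two oxygens ortho to C4a (the future O1 and the chelated C5 hydroxyl) have to be told apart. The key step uses the fact that C4 (the ketone carbon of ring C) and its neighbour C3 (one dehydration away from a tertiary carbinol) are both carbonyl-derived carbons. A ring A aldehyde carbon acting as an acyl anion (C4) can therefore be joined to a ring B aryl ketone carbon (C3) that is held in reach by the O1–C2 tether.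

## Logic of the disconnections

18 is traced back to 17 by cutting the three aryl O–CH2 bonds of the acetal protecting groups. Removing them last keeps every phenol masked while bases, organometallics and heat are in use. The demand on the forward step is an acid mild enough to leave each prenyl group beside its newly freed phenol.

17 is traced back to 15 by formal addition of water across C2=C3. No bond of the skeleton is cut, but C3 becomes a carbinol carbon beside the C4 ketone, which is the pattern a benzoin reaction makes. The forward elimination must take its hydrogen from C2, which is not acidic, so the tertiary hydroxyl has to be activated under neutral conditions and leave with a syn hydrogen or by ionisation.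

15 is traced back to 14 by cutting C3–C4, the bond between two carbonyl-derived carbons. This opens ring C and gives a keto-aldehyde in which each half already carries its prenyl group and its protected oxygens. The forward step must reverse the polarity of the aldehyde only, and the six-membered closure must be faster than base-mediated aldol closure of the same substrate.

14 is traced back to 7 and 13 by cutting the O1–C2 ether bond. This is the convergent cut: it separates a ring A salicylaldehyde from a ring B chloromethyl ketone of similar size. The forward O-alkylation must be run so gently that the product does not condense with its own aldehyde.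

13 is traced back to 10 and 11 (through 12) by cutting the bond between C1' and the ketone carbon. The aryl metal has to add once to an acyl donor that also carries a displaceable chloride, which a chelating N-methoxy-N-methyl amide allows. 10 is traced back to 9 by cutting the protecting O–CH2 bond, and 9 to 8 and 3 by cutting the C3'–prenyl bond. The forward C-alkylation must go to the ortho carbon rather than to oxygen; the bromine blocks the para position and later becomes the metal.

7 is traced back to 4 (through 6 and 5) by two retro-[3,3] shifts that return the prenyl group from carbon to the phenol oxygen. The reason is regiochemical: a group that leaves an oxygen and travels ortho and then para can only arrive at the carbon between the two protected oxygens, which is the future C6. The forward rearrangement requires the second shift to outrun tautomerisation of 5.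

4 is traced back to 2 and 3, and 2 to 1, by cutting O–C bonds. The chelated hydroxyl of 1 is distinguished from the other two by its hydrogen bond, so 2 needs no extra differentiation step. The only demand is that the protection stop at two groups.

## Other disconnections considered

Alternative 1: The cut is at both prenyl–arene bonds, C6–C1'' and C3'–C1''', by retro-[3,3] shifts that return each prenyl group to the neighbouring oxygen as a 2-methylbut-3-en-2-yl ether.
- Forward route: genistein A1 would be silylated at its most acidic hydroxyl (C7) and converted at O5 and O4' into the bis-ether A2. Heating A2, optionally with Eu(fod)3 (trivalent europium), should cause two Claisen shifts and give A3; fluoride would then release the target.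
- In favour: the isoflavone skeleton is bought whole and both prenyl groups arrive in one operation. A reversed-prenyl ether delivers a normal prenyl group directly to the ortho carbon. C6 is the only free ortho position of O5, and C3' and C5' are equivalent. The last step uses fluoride rather than acid. On step economy (about five steps) and on the final deprotection this plan is better than the chosen one. On regiocontrol at C6 it is its equal.
- Against: everything depends on making a tertiary allyl ether at the chelated, peri-hindered C5 hydroxyl. The usual methods work best on unhindered phenols. These are CuCl2 (divalent copper) with a 1,1-dimethylpropargyl ester followed by semi-hydrogenation over Pd/CaCO3 poisoned with Pb(OAc)2, or Pd(PPh3)4 (zerovalent palladium) with a tertiary allyl carbonate. Tertiary aryl ethers can also ionise and lose the allyl unit on heating, the ring A dienone could relay the group on to C8, and freshly freed phenols beside prenyl groups at high temperature invite chroman formation.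
- Comparison: structurally both plans reach the same pattern. Mechanistically this one is purely pericyclic, whereas the chosen plan is polar and organocatalytic. The chosen plan is about twice as long but spreads its risk over steps that each have close analogy, where this plan concentrates it in one difficult etherification.

Alternative 2: The cut is through ring A at C8–C8a and C4a–C5, so the benzene ring is assembled from acyclic pieces.
- Forward route: the bis(silyloxy)diene A4 would add to the bromoalkynone A5 (conjugate addition, ring closure, loss of methanol) to give the bromo-deoxybenzoin A6. A6 still needs the C2 carbon and a copper-mediated O1–C8a closure at the bromide.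
- In favour: the substitution pattern of ring A is written into A4, so the C6-versus-C8 question does not arise. On this point the plan is better than the chosen one, which relies on the second sigmatropic shift of step 3. The ring A hydroxyls arrive unprotected, the conditions are mild, and convergence is equal (each half carries one prenyl group).
- Against: A6 has a free hydroxyl ortho to the ketone on the prenyl side. The classical one-carbon ring closure through that oxygen would be expected to outpace the metal-mediated closure at bromine and would lead to the 8-prenyl-5-bromo isomer. The chelated hydroxyl would therefore have to be protected selectively. A5 has an acidic benzylic CH2 between an arene and an ynone (isomerisation to an allenyl ketone) and a bromoalkyne that can react by addition–elimination. A4 is hydrolytically labile.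
- Comparison: the key step here builds ring A but leaves ring C to be made afterwards. The chosen key step makes the ring that joins the two halves and needs only dehydration afterwards. In step count this plan is expected to be longer than the chosen one.

Alternative 3: The cut is through ring B at C1'–C2' and C5'–C6'.
- Forward route: the 3-ethynylchromone A7 would undergo a [4+2] cycloaddition with the silyloxydiene A8. This could be thermal, or use CoBr2(dppe) (divalent cobalt precatalyst) reduced by zinc in the presence of ZnI2. The product is the cyclohexa-1,4-diene A9, which must then be dehydrogenated to the arene and deprotected.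
- In favour: the 4'-oxygen/3'-prenyl relationship is fixed by A8, and the cobalt-catalysed variant is mild and para-selective for 2-substituted dienes. No aryl metal, no polarity reversal and no base-sensitive keto-aldehyde are involved. In mildness of the key step this plan is the equal of, or better than, the chosen one.
- Against: it constructs the simplest ring of the target, a 1,2,4-trisubstituted benzene that the chosen plan buys as 8. The ring A problem is untouched: every ring A step of the chosen plan is still needed, followed by conversion into a 3-halochromone and alkynylation to reach A7. A8 contains a third alkene that can bind low-valent cobalt, the thermal variant needs forcing conditions for an unactivated alkyne, and the dehydrogenation of A9 must spare two prenyl groups and an electron-rich ring A.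
- Comparison: structurally the new bonds lie far from the real difficulty (C6 versus C8). Mechanistically it is a cycloaddition plus oxidation against an organocatalytic closure plus elimination. In step economy it is expected to be clearly longer than the chosen plan.

Key step: step 8

Assumption: 2,4,6-trihydroxybenzaldehyde (1), the formylation product of phloroglucinol, is taken as a purchased starting material, which saves one step.

Remark on the precursor: 14 keeps all three phenols as MOM ethers (no free chelating hydroxyl beside the formyl group, stable to every basic step, one joint deprotection) and is used without storage. Its benzaldehyde carbons C1 to C6 become C4a, C5, C6, C7, C8 and C8a, so the prenyl group ends at C6. Species that exist only bound to the carbene catalyst are described in the Why line of step 8.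

## Route

Step 1
Reactants: 1 2,4,6-trihydroxybenzaldehyde
Product: 2 2-hydroxy-4,6-bis(methoxymethoxy)benzaldehyde
Conditions: MOMCl (2.2 equiv), i-Pr2NEt (3 equiv), CH2Cl2, 0 °C to rt
Reagents that add atoms: chloromethyl methyl ether (MOMCl), COCCl
Why: Base-mediated acetal ether formation (Williamson type); the para hydroxyl and one ortho hydroxyl react, while the remaining ortho hydroxyl is held in a hydrogen bond to the formyl oxygen and is much less nucleophilic, so the reaction should stop at the bis-ether.

Step 2
Reactants: 2 2-hydroxy-4,6-bis(methoxymethoxy)benzaldehyde; 3 prenyl bromide (1-bromo-3-methylbut-2-ene)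
Product: 4 2,4-bis(methoxymethoxy)-6-[(3-methylbut-2-en-1-yl)oxy]benzaldehyde
Conditions: 3 (1.3 equiv), K2CO3 (2 equiv), acetone, reflux
Reagents that add atoms: none
Why: Williamson ether synthesis; carbonate deprotonates the chelated phenol and the phenoxide displaces bromide at the primary allylic carbon by SN2.

Step 3
Reactants: 4 2,4-bis(methoxymethoxy)-6-[(3-methylbut-2-en-1-yl)oxy]benzaldehyde
Product: 7 6-hydroxy-2,4-bis(methoxymethoxy)-3-(3-methylbut-2-en-1-yl)benzaldehyde, via ortho-dienone 5 (not isolated), via para-dienone 6 (not isolated)
Conditions: PhNEt2, 200 °C, sealed tube, Ar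
Reagents that add atoms: none
Why: Para-Claisen rearrangement (Claisen shift followed by Cope shift): the first [3,3] shift places a 1,1-dimethylallyl group on the free ortho carbon (5), the crowded quaternary carbon beside two oxygenated ring carbons drives a second [3,3] shift to the para carbon (6), and enolisation gives the phenol; both shifts are intramolecular, so the prenyl group can only arrive para to the oxygen it left, which is the carbon between the two MOM ethers, and the transient stereocentres of 5 and 6 vanish on aromatisation.

Step 4
Reactants: 8 4-bromophenol; 3 prenyl bromide (1-bromo-3-methylbut-2-ene)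
Product: 9 4-bromo-2-(3-methylbut-2-en-1-yl)phenol
Conditions: NaH (1.0 equiv), toluene, 0 °C to rt; then 3 (1.0 equiv), rt
Reagents that add atoms: none
Why: ortho-C-Alkylation of a sodium phenoxide in a non-polar solvent; the tight, aggregated ion pair shields oxygen and delivers the allylic halide to the ortho carbon, bromine blocks the para position, and one equivalent of 3 limits double alkylation.

Step 5
Reactants: 9 4-bromo-2-(3-methylbut-2-en-1-yl)phenol
Product: 10 4-bromo-1-(methoxymethoxy)-2-(3-methylbut-2-en-1-yl)benzene
Conditions: MOMCl (1.3 equiv), i-Pr2NEt (2 equiv), CH2Cl2, 0 °C to rt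
Reagents that add atoms: chloromethyl methyl ether (MOMCl), COCCl
Why: Base-mediated acetal ether formation on an unhindered phenol; it also removes the free hydroxyl that could otherwise add to the prenyl group or quench the organometallic of step 6.

Step 6
Reactants: 10 4-bromo-1-(methoxymethoxy)-2-(3-methylbut-2-en-1-yl)benzene; 11 2-chloro-N-methoxy-N-methylacetamide
Product: 13 2-chloro-1-[4-(methoxymethoxy)-3-(3-methylbut-2-en-1-yl)phenyl]ethan-1-one, via arylmagnesium bromide 12 (not isolated)
Conditions: Mg turnings (I2 cat.), THF, 50 °C; then 11, THF, −10 to 0 °C; aq NH4Cl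
Reagents that add atoms: none
Why: Grignard formation followed by Weinreb ketone synthesis; the magnesium-chelated tetrahedral adduct of 11 is stable until the quench, so a second addition and attack at the C–Cl carbon are not expected, and the MOM ether and the alkene are inert to the aryl magnesium.

Step 7
Reactants: 7 6-hydroxy-2,4-bis(methoxymethoxy)-3-(3-methylbut-2-en-1-yl)benzaldehyde; 13 2-chloro-1-[4-(methoxymethoxy)-3-(3-methylbut-2-en-1-yl)phenyl]ethan-1-one
Product: 14 2,4-bis(methoxymethoxy)-6-{2-[4-(methoxymethoxy)-3-(3-methylbut-2-en-1-yl)phenyl]-2-oxoethoxy}-3-(3-methylbut-2-en-1-yl)benzaldehyde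
Conditions: K2CO3 (1.5 equiv), KI (10 mol%), acetone, 20 °C; used directly in step 8
Reagents that add atoms: none
Why: Williamson ether synthesis with Finkelstein activation; the phenoxide of 7 displaces halide next to a carbonyl in a fast SN2 reaction, and room temperature with a mild carbonate is chosen so that the product does not enter the Rap–Stoermer aldol condensation to a 2-aroylbenzofuran, which normally needs heat.

Step 8
Reactants: 14 2,4-bis(methoxymethoxy)-6-{2-[4-(methoxymethoxy)-3-(3-methylbut-2-en-1-yl)phenyl]-2-oxoethoxy}-3-(3-methylbut-2-en-1-yl)benzaldehyde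
Product: 15 racemic 3-hydroxy-5,7-bis(methoxymethoxy)-3-[4-(methoxymethoxy)-3-(3-methylbut-2-en-1-yl)phenyl]-6-(3-methylbut-2-en-1-yl)chroman-4-one
Conditions: 2-(pentafluorophenyl)-6,7-dihydro-5H-pyrrolo[2,1-c][1,2,4]triazol-2-ium tetrafluoroborate (15 mol%), Et3N (30 mol%), toluene (0.05 M), 25 to 45 °C, Ar
Reagents that add atoms: none
Why: Et3N frees the carbene from the triazolium salt, and the carbene adds to the formyl carbon of 14, the only carbonyl that carries the hydrogen needed for the next proton shift. Proton transfer gives the enaminol (Breslow intermediate), an acyl anion equivalent at the future C4. This carbon attacks the tethered aryl ketone carbon (future C3) in a 6-exo-trig closure, the ketone C=O remaining outside the new ring, which forms C3–C4 and ring C; proton shift and loss of the carbene give 15 and return the catalyst. The closest known reaction type is the carbene-catalysed intramolecular crossed aldehyde–ketone benzoin cyclisation that gives 3-hydroxychroman-4-ones. The new stereocentre C3 is formed without control because the catalyst is achiral, so 15 is racemic, which is acceptable because C3 becomes trigonal in step 9. The step needs selectivity between the two carbonyls and between benzoin and aldol closure: the ketone cannot form an acyl anion equivalent, the tether and high dilution favour ring closure over intermolecular benzoin, and a substoichiometric weak amine in toluene should not enolise the OCH2 group fast enough for the five-membered aldol closure. The electron-poor N-C6F5 group makes the azolium acidic enough for Et3N and suits an electron-rich aldehyde with two ortho substituents, which forms the enaminol slowly.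

Step 9
Reactants: 15 racemic 3-hydroxy-5,7-bis(methoxymethoxy)-3-[4-(methoxymethoxy)-3-(3-methylbut-2-en-1-yl)phenyl]-6-(3-methylbut-2-en-1-yl)chroman-4-one
Product: 17 5,7-bis(methoxymethoxy)-3-[4-(methoxymethoxy)-3-(3-methylbut-2-en-1-yl)phenyl]-6-(3-methylbut-2-en-1-yl)-4H-chromen-4-one, via sulfamate ester 16 (not isolated)
Conditions: Burgess reagent (methyl N-(triethylammoniosulfonyl)carbamate, 2 equiv), toluene, 60 °C
Reagents that add atoms: none
Why: Burgess dehydration; the tertiary hydroxyl is sulfonylated to 16 and the sulfamate leaves with a syn hydrogen of C2 through a cyclic transition state (or by ionisation to the 4-alkoxyphenyl-stabilised cation followed by loss of a C2 proton), C2 is the only neighbour of C3 that carries hydrogen so only the chromone C2=C3 bond can form, and the neutral conditions spare MOM ethers and prenyl groups; the stereocentre is erased.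

Step 10
Reactants: 17 5,7-bis(methoxymethoxy)-3-[4-(methoxymethoxy)-3-(3-methylbut-2-en-1-yl)phenyl]-6-(3-methylbut-2-en-1-yl)-4H-chromen-4-one
Product: 18 lupalbigenin (5,7-dihydroxy-3-[4-hydroxy-3-(3-methylbut-2-en-1-yl)phenyl]-6-(3-methylbut-2-en-1-yl)-4H-chromen-4-one)
Conditions: 3 M aq HCl/MeOH (1:5), 45 °C, stopped at full conversion
Reagents that add atoms: none
Why: Acid-catalysed acetal exchange with methanol removes the three MOM groups, the C5 ether peri to the carbonyl first; dilute acid, moderate temperature and an early stop are chosen so that the prenyl double bonds do not add the neighbouring phenols.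

## Compound list

1 | 2,4,6-trihydroxybenzaldehyde | O=Cc1c(O)cc(O)cc1O | starting material
2 | 2-hydroxy-4,6-bis(methoxymethoxy)benzaldehyde | O=Cc1c(O)cc(OCOC)cc1OCOC | intermediate
3 | prenyl bromide (1-bromo-3-methylbut-2-ene) | CC(C)=CCBr | starting material
4 | 2,4-bis(methoxymethoxy)-6-[(3-methylbut-2-en-1-yl)oxy]benzaldehyde | O=Cc1c(OCC=C(C)C)cc(OCOC)cc1OCOC | intermediate
5 | ortho-dienone: racemic 2,4-bis(methoxymethoxy)-5-(2-methylbut-3-en-2-yl)-6-oxocyclohexa-1,3-diene-1-carbaldehyde (not isolated) | O=CC1=C(OCOC)C=C(OCOC)C(C(C)(C)C=C)C1=O | intermediate
6 | para-dienone: racemic 2,4-bis(methoxymethoxy)-3-(3-methylbut-2-en-1-yl)-6-oxocyclohexa-1,4-diene-1-carbaldehyde (not isolated) | O=CC1=C(OCOC)C(CC=C(C)C)C(OCOC)=CC1=O | intermediate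
7 | 6-hydroxy-2,4-bis(methoxymethoxy)-3-(3-methylbut-2-en-1-yl)benzaldehyde | O=Cc1c(O)cc(OCOC)c(CC=C(C)C)c1OCOC | intermediate
8 | 4-bromophenol | Oc1ccc(Br)cc1 | starting material
9 | 4-bromo-2-(3-methylbut-2-en-1-yl)phenol | CC(C)=CCc1cc(Br)ccc1O | intermediate
10 | 4-bromo-1-(methoxymethoxy)-2-(3-methylbut-2-en-1-yl)benzene | COCOc1ccc(Br)cc1CC=C(C)C | intermediate
11 | 2-chloro-N-methoxy-N-methylacetamide | CON(C)C(=O)CCl | starting material
12 | [4-(methoxymethoxy)-3-(3-methylbut-2-en-1-yl)phenyl]magnesium bromide (not isolated) | COCOc1ccc([Mg]Br)cc1CC=C(C)C | intermediate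
13 | 2-chloro-1-[4-(methoxymethoxy)-3-(3-methylbut-2-en-1-yl)phenyl]ethan-1-one | O=C(CCl)c1ccc(OCOC)c(CC=C(C)C)c1 | intermediate
14 | 2,4-bis(methoxymethoxy)-6-{2-[4-(methoxymethoxy)-3-(3-methylbut-2-en-1-yl)phenyl]-2-oxoethoxy}-3-(3-methylbut-2-en-1-yl)benzaldehyde | O=Cc1c(OCC(=O)c2ccc(OCOC)c(CC=C(C)C)c2)cc(OCOC)c(CC=C(C)C)c1OCOC | intermediate
15 | racemic 3-hydroxy-5,7-bis(methoxymethoxy)-3-[4-(methoxymethoxy)-3-(3-methylbut-2-en-1-yl)phenyl]-6-(3-methylbut-2-en-1-yl)chroman-4-one | COCOc1cc2c(c(OCOC)c1CC=C(C)C)C(=O)C(O)(c1ccc(OCOC)c(CC=C(C)C)c1)CO2 | intermediate
16 | sulfamate ester: racemic triethylammonium salt of the O3-[N-(methoxycarbonyl)sulfamate] of 15 (not isolated) | COCOc1cc2c(c(OCOC)c1CC=C(C)C)C(=O)C(OS(=O)(=O)[N-]C(=O)OC)(c1ccc(OCOC)c(CC=C(C)C)c1)CO2.CC[NH+](CC)CC | intermediate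
17 | 5,7-bis(methoxymethoxy)-3-[4-(methoxymethoxy)-3-(3-methylbut-2-en-1-yl)phenyl]-6-(3-methylbut-2-en-1-yl)-4H-chromen-4-one | COCOc1cc2occ(-c3ccc(OCOC)c(CC=C(C)C)c3)c(=O)c2c(OCOC)c1CC=C(C)C | intermediate
18 | lupalbigenin | CC(C)=CCc1cc(-c2coc3cc(O)c(CC=C(C)C)c(O)c3c2=O)ccc1O | target

## Step count and least certain steps

Total: 10 steps. Longest linear sequence: 7 steps (1 → 2 → 4 → 7 → 14 → 15 → 17 → 18; the ring B branch 8 → 9 → 10 → 13 → 14 → 15 → 17 → 18 is equally long).

Step 8 (key step). The most likely failure is slow addition of the carbene to a formyl group that has two ortho oxygen substituents and is deactivated by three donor oxygens. Amine-mediated enolisation of the OCH2 group with five-membered aldol closure, or reversal of the benzoin addition at the electron-rich ketone, could then overtake the ring closure. The fallback changes how ring C and the C3–C1' bond are made; it sets out from 7 and from 10 (through 12) and returns at 17.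
- Compound 7 would be treated with MeMgBr (excess, THF, 0 °C) to give the carbinol 2-(1-hydroxyethyl)-3,5-bis(methoxymethoxy)-4-(3-methylbut-2-en-1-yl)phenol F1.
- F1 would be oxidised with MnO2 (CH2Cl2) to the acetophenone 1-[6-hydroxy-2,4-bis(methoxymethoxy)-3-(3-methylbut-2-en-1-yl)phenyl]ethan-1-one F2.
- Condensation with N,N-dimethylformamide dimethyl acetal (90 °C) should give the enaminone (E)-3-(dimethylamino)-1-[6-hydroxy-2,4-bis(methoxymethoxy)-3-(3-methylbut-2-en-1-yl)phenyl]prop-2-en-1-one F3.
- I2/pyridine in CHCl3 should close ring C with iodination to 3-iodo-5,7-bis(methoxymethoxy)-6-(3-methylbut-2-en-1-yl)-4H-chromen-4-one F4.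
- In parallel, 12 would be quenched with 2-isopropoxy-4,4,5,5-tetramethyl-1,3,2-dioxaborolane to the boronic ester 2-[4-(methoxymethoxy)-3-(3-methylbut-2-en-1-yl)phenyl]-4,4,5,5-tetramethyl-1,3,2-dioxaborolane F5.
- Suzuki–Miyaura coupling of F4 with F5 (Pd(dppf)Cl2, a divalent palladium precatalyst, K2CO3, dioxane/H2O, 80 °C) would form the C3–C1' bond and give 17.

Step 3. The ortho-dienone may tautomerise before the second shift, which would leave a 1,1-dimethylallyl group on the ortho carbon. At 200 °C the allyl unit or an acetal may also be lost. The fallback replaces the sigmatropic relay by directed metalation; it sets out from 2 and returns at 7.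
- Compound 2 would be silylated (TIPSOTf, 2,6-lutidine) to 2,4-bis(methoxymethoxy)-6-[(triisopropylsilyl)oxy]benzaldehyde F6.
- Lithium 4-methylpiperazin-1-ide (THF, −20 °C) would mask the formyl group in situ as the lithium α-amino alkoxide lithium [2,4-bis(methoxymethoxy)-6-(triisopropylsilyloxy)phenyl](4-methylpiperazin-1-yl)methanolate F7.
- n-BuLi/TMEDA should then lithiate the carbon between the two MOM ethers, the most activated position, and CuBr·SMe2 followed by 3 would introduce the prenyl group.
- Aqueous work-up returns the aldehyde 2,4-bis(methoxymethoxy)-3-(3-methylbut-2-en-1-yl)-6-[(triisopropylsilyl)oxy]benzaldehyde F8, and Bu4NF gives 7.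

Step 4. O-Alkylation and double C-alkylation may compete with the ortho-C-alkylation, and the product phenol may add to its own prenyl group on acidic work-up or chromatography. The fallback uses a halogen as the regiochemical handle instead of the phenoxide; it sets out from 8 and returns at 10.
- Compound 8 would be brominated (Br2, 1 equiv, CH2Cl2, 0 °C) to 2,4-dibromophenol F9 and protected (MOMCl, i-Pr2NEt) as 2,4-dibromo-1-(methoxymethoxy)benzene F10.
- i-PrMgCl·LiCl (THF, −15 °C) should exchange the bromine ortho to the chelating acetal oxygen selectively, giving [5-bromo-2-(methoxymethoxy)phenyl]magnesium chloride F11.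
- CuI (10 mol%) and 3 would then give 10.

Step 7. The new aryloxymethyl ketone may be enolised by the carbonate and attack the neighbouring formyl group, followed by dehydration (Rap–Stoermer condensation). The fallback forms the ether under neutral redox-condensation conditions instead of by phenoxide alkylation; it sets out from 13 (with 7) and returns at 14.
- Compound 13 would be heated with HCO2Na in aqueous ethanol to give 2-[4-(methoxymethoxy)-3-(3-methylbut-2-en-1-yl)phenyl]-2-oxoethyl formate F12.
- F12 hydrolyses in the same pot to 2-hydroxy-1-[4-(methoxymethoxy)-3-(3-methylbut-2-en-1-yl)phenyl]ethan-1-one F13.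
- A Mitsunobu reaction of F13 with the acidic phenol 7 (PPh3, DIAD, toluene, 0 °C to rt) would give 14 without any base present.

Step 10. The acid may promote addition of a freed phenol to the neighbouring prenyl double bond (closure to dimethylchroman rings at O5, O7 or O4'). The fallback avoids protic acid by a silyl-transfer deprotection; it sets out from 17 and returns at 18. Compound 17 would be treated with TMSOTf and 2,2'-bipyridyl (CH2Cl2, 0 °C), which should convert the aryl MOM ethers into the tris(silyl ether) 3-[3-(3-methylbut-2-en-1-yl)-4-(trimethylsilyloxy)phenyl]-6-(3-methylbut-2-en-1-yl)-5,7-bis(trimethylsilyloxy)-4H-chromen-4-one F14. Water or K2CO3/MeOH at room temperature would then release 18.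

Further compounds

F1 | step 8 | racemic 2-(1-hydroxyethyl)-3,5-bis(methoxymethoxy)-4-(3-methylbut-2-en-1-yl)phenol | CC(O)c1c(O)cc(OCOC)c(CC=C(C)C)c1OCOC
F2 | step 8 | 1-[6-hydroxy-2,4-bis(methoxymethoxy)-3-(3-methylbut-2-en-1-yl)phenyl]ethan-1-one | CC(=O)c1c(O)cc(OCOC)c(CC=C(C)C)c1OCOC
F3 | step 8 | (E)-3-(dimethylamino)-1-[6-hydroxy-2,4-bis(methoxymethoxy)-3-(3-methylbut-2-en-1-yl)phenyl]prop-2-en-1-one | CN(C)/C=C/C(=O)c1c(O)cc(OCOC)c(CC=C(C)C)c1OCOC
F4 | step 8 | 3-iodo-5,7-bis(methoxymethoxy)-6-(3-methylbut-2-en-1-yl)-4H-chromen-4-one | COCOc1cc2occ(I)c(=O)c2c(OCOC)c1CC=C(C)C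
F5 | step 8 | 2-[4-(methoxymethoxy)-3-(3-methylbut-2-en-1-yl)phenyl]-4,4,5,5-tetramethyl-1,3,2-dioxaborolane | COCOc1ccc(B2OC(C)(C)C(C)(C)O2)cc1CC=C(C)C
F6 | step 3 | 2,4-bis(methoxymethoxy)-6-[(triisopropylsilyl)oxy]benzaldehyde | O=Cc1c(O[Si](C(C)C)(C(C)C)C(C)C)cc(OCOC)cc1OCOC
F7 | step 3 | racemic lithium [2,4-bis(methoxymethoxy)-6-(triisopropylsilyloxy)phenyl](4-methylpiperazin-1-yl)methanolate | [Li+].[O-]C(N1CCN(C)CC1)c1c(O[Si](C(C)C)(C(C)C)C(C)C)cc(OCOC)cc1OCOC
F8 | step 3 | 2,4-bis(methoxymethoxy)-3-(3-methylbut-2-en-1-yl)-6-[(triisopropylsilyl)oxy]benzaldehyde | O=Cc1c(O[Si](C(C)C)(C(C)C)C(C)C)cc(OCOC)c(CC=C(C)C)c1OCOC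
F9 | step 4 | 2,4-dibromophenol | Oc1ccc(Br)cc1Br
F10 | step 4 | 2,4-dibromo-1-(methoxymethoxy)benzene | COCOc1ccc(Br)cc1Br
F11 | step 4 | [5-bromo-2-(methoxymethoxy)phenyl]magnesium chloride | COCOc1ccc(Br)cc1[Mg]Cl
F12 | step 7 | 2-[4-(methoxymethoxy)-3-(3-methylbut-2-en-1-yl)phenyl]-2-oxoethyl formate | O=COCC(=O)c1ccc(OCOC)c(CC=C(C)C)c1
F13 | step 7 | 2-hydroxy-1-[4-(methoxymethoxy)-3-(3-methylbut-2-en-1-yl)phenyl]ethan-1-one | O=C(CO)c1ccc(OCOC)c(CC=C(C)C)c1
F14 | step 10 | 3-[3-(3-methylbut-2-en-1-yl)-4-(trimethylsilyloxy)phenyl]-6-(3-methylbut-2-en-1-yl)-5,7-bis(trimethylsilyloxy)-4H-chromen-4-one | CC(C)=CCc1cc(-c2coc3cc(O[Si](C)(C)C)c(CC=C(C)C)c(O[Si](C)(C)C)c3c2=O)ccc1O[Si](C)(C)C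
A1 | alternative 1 | genistein (5,7-dihydroxy-3-(4-hydroxyphenyl)-4H-chromen-4-one) | O=c1c(-c2ccc(O)cc2)coc2cc(O)cc(O)c12
A2 | alternative 1 | 5-[(2-methylbut-3-en-2-yl)oxy]-3-{4-[(2-methylbut-3-en-2-yl)oxy]phenyl}-7-[(triisopropylsilyl)oxy]-4H-chromen-4-one | C=CC(C)(C)Oc1ccc(-c2coc3cc(O[Si](C(C)C)(C(C)C)C(C)C)cc(OC(C)(C)C=C)c3c2=O)cc1
A3 | alternative 1 | 7-O-triisopropylsilyl-lupalbigenin | CC(C)=CCc1cc(-c2coc3cc(O[Si](C(C)C)(C(C)C)C(C)C)c(CC=C(C)C)c(O)c3c2=O)ccc1O
A4 | alternative 2 | 1-methoxy-2-(3-methylbut-2-en-1-yl)-1,3-bis(trimethylsilyloxy)buta-1,3-diene | COC(O[Si](C)(C)C)=C(CC=C(C)C)C(=C)O[Si](C)(C)C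
A5 | alternative 2 | 4-bromo-1-[4-(methoxymethoxy)-3-(3-methylbut-2-en-1-yl)phenyl]but-3-yn-2-one | O=C(Cc1ccc(OCOC)c(CC=C(C)C)c1)C#CBr
A6 | alternative 2 | 1-[2-bromo-4,6-dihydroxy-5-(3-methylbut-2-en-1-yl)phenyl]-2-[4-(methoxymethoxy)-3-(3-methylbut-2-en-1-yl)phenyl]ethan-1-one | O=C(Cc1ccc(OCOC)c(CC=C(C)C)c1)c1c(Br)cc(O)c(CC=C(C)C)c1O
A7 | alternative 3 | 3-ethynyl-5,7-bis(methoxymethoxy)-6-(3-methylbut-2-en-1-yl)-4H-chromen-4-one | C#Cc1coc2cc(OCOC)c(CC=C(C)C)c(OCOC)c2c1=O
A8 | alternative 3 | tert-butyldimethyl[(6-methyl-3-methylidenehepta-1,5-dien-2-yl)oxy]silane | C=C(O[Si](C)(C)C(C)(C)C)C(=C)CC=C(C)C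
A9 | alternative 3 | 3-[4-(tert-butyldimethylsilyloxy)-3-(3-methylbut-2-en-1-yl)cyclohexa-1,4-dien-1-yl]-5,7-bis(methoxymethoxy)-6-(3-methylbut-2-en-1-yl)-4H-chromen-4-one | COCOc1cc2occ(C3=CCC(O[Si](C)(C)C(C)(C)C)=C(CC=C(C)C)C3)c(=O)c2c(OCOC)c1CC=C(C)C
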